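**Retrosynthetic overview**
1. Target 14 comes from its benzyl ester 13 by a final hydrogenolysis, so the depside aryl ester never meets base.
2. The strategy rests on ring A: ester-bearing C1 sits between hydroxyl-bearing C2 and methyl-bearing C6, with methoxyl on C4, so the oxygens on C2 and C4 are 1,3-related. This ring is cut at C1–C2 and C5–C6 into the 1,1,3-trioxygenated diene 4 and the but-2-ynoate triple bond of 9; loss of trimethylsilanol aromatises the adduct.
3. Ring A is the only ring built. Ring B comes intact from olivetolic acid 5 by way of benzyl ester 7 and acylation of its unchelated 4-hydroxyl with but-2-ynoic acid 8, so the depside ester oxygen is in place before the hindered benzoate exists.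
4. The chelated 2-hydroxyl of ring B is not benzylated, because direct benzylation would etherify the 4-hydroxyl first. It is masked only in the flask as a trimethylsilyl ether during the cycloaddition.
5. Diene 4 comes from methyl (E)-3-methoxybut-2-enoate 1 by saponification, silyl ester formation and γ-deprotonation/O-silylation.

Key step: step 6

Remark: the target has no stereocentre. Ring A is the 2-hydroxy-4-methoxy-6-methylbenzoyl ring (C1 = carbonyl-bearing carbon); ring B is the pentyl-substituted salicylic acid ring (C1 = carboxyl-bearing carbon).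

**Route**

Step 1
Reactants: 1 methyl (E)-3-methoxybut-2-enoate
Product: 2 (E)-3-methoxybut-2-enoic acid
Conditions: NaOH (1.2 equiv), MeOH/H2O, 60 °C; then 1 M HCl to pH 3, 0 °C
Reagents that add atoms: sodium hydroxide, [Na+].[OH-]
Why: Ester saponification, in which the enol ether is inert to base and brief cold acidification to pH 3 should precipitate the acid before the enol ether can hydrolyse.

Step 2
Reactants: 2 (E)-3-methoxybut-2-enoic acid
Product: 3 trimethylsilyl (E)-3-methoxybut-2-enoate
Conditions: Me3SiCl, Et3N, Et2O, 0 °C to rt; filter, distil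
Reagents that add atoms: chlorotrimethylsilane, C[Si](C)(C)Cl
Why: O-Silylation of a carboxylic acid with a chlorosilane and an amine base should give a distillable silyl ester that already carries one of the two silyloxy groups of the diene.

Step 3
Reactants: 3 trimethylsilyl (E)-3-methoxybut-2-enoate
Product: 4 3-methoxy-1,1-bis(trimethylsilyloxy)buta-1,3-diene
Conditions: LiN(iPr)2 (1.1 equiv), THF, −78 °C; Me3SiCl, −78 °C to rt; pentane, filter, distil
Reagents that add atoms: chlorotrimethylsilane, C[Si](C)(C)Cl
Why: Kinetic γ-deprotonation at the only enolisable position (the C4 methyl) and O-silylation of the vinylogous ester enolate is the standard preparation of Brassard-type vinylketene acetals, applied here to a silyl ester so that both ketene acetal oxygens carry trimethylsilyl.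

Step 4
Reactants: 5 olivetolic acid; 6 benzyl bromide
Product: 7 benzyl 2,4-dihydroxy-6-pentylbenzoate
Conditions: KHCO3 (1.1 equiv), DMF, rt
Reagents that add atoms: none
Why: SN2 O-alkylation of the carboxylate, in which bicarbonate ionises only the carboxylic acid and not the phenols, so no ether should form, and room temperature avoids decarboxylation of the β-resorcylic acid.

Step 5
Reactants: 7 benzyl 2,4-dihydroxy-6-pentylbenzoate; 8 but-2-ynoic acid
Product: 9 benzyl 4-(but-2-ynoyloxy)-2-hydroxy-6-pentylbenzoate
Conditions: DCC (1.1 equiv), DMAP (5 mol%), CH2Cl2, 0 °C to rt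
Reagents that add atoms: none
Why: Steglich esterification, in which the acyl group is transferred to the free, unhindered 4-hydroxyl while the 2-hydroxyl is held in a hydrogen bond to the adjacent benzyl ester carbonyl and should not be acylated.

Step 6
Reactants: 9 benzyl 4-(but-2-ynoyloxy)-2-hydroxy-6-pentylbenzoate; 4 3-methoxy-1,1-bis(trimethylsilyloxy)buta-1,3-diene
Product: 13 benzyl 2-hydroxy-4-[(2-hydroxy-4-methoxy-6-methylbenzoyl)oxy]-6-pentylbenzoate, via ring-B trimethylsilyl ether 10 (not isolated), via cyclohexa-1,4-diene cycloadduct 11 (not isolated), via doubly silylated depside ester 12 (not isolated)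
Conditions: BSA (1.5 equiv), CH2Cl2, rt, then evaporate volatiles; 4 (3 equiv), PhMe, 120 °C, sealed tube; then 1 M HCl, THF, 0 °C
Reagents that add atoms: none
Why: With the chelated ring-B phenol capped as its silyl ether 10 so that it cannot protonate the ketene acetal, diene 4 and the triple bond of the ynoate combine in a thermal, normal-electron-demand [4+2] cycloaddition with an unsymmetrical transition state: the CH2 terminus of the diene bonds to the methyl-bearing β-carbon (ring A C5–C6) and the ketene acetal carbon to the α-carbon (ring A C1–C2). The closest known reaction type is the Diels–Alder benzannulation of Brassard-type vinylketene acetals with acetylenic esters, which ends in eliminative aromatisation. Ring A is closed by this intermolecular cycloaddition, both ring bonds being made in the one event; cycloadduct 11 then loses trimethylsilanol by 1,4-elimination (a C5 hydrogen and one C2 silyloxy group) to give arene 12, and dilute acid frees both phenols to give 13. No stereocentre is created, because the two sp3 ring carbons of 11 each carry two identical substituents. Only the orientation of the partners has to be controlled: the three donor oxygens make the unsubstituted terminus of 4 its most nucleophilic carbon, and the ynoate, rendered more electron-poor by its aryl ester than an alkyl ester would be, is electrophilic at the β-carbon, so hydroxyl falls on C2, methoxyl on C4 and methyl on C6.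

Step 7
Reactants: 13 benzyl 2-hydroxy-4-[(2-hydroxy-4-methoxy-6-methylbenzoyl)oxy]-6-pentylbenzoate
Product: 14 2-hydroxy-4-[(2-hydroxy-4-methoxy-6-methylbenzoyl)oxy]-6-pentylbenzoic acid
Conditions: H2 (1 atm), 10% Pd/C, EtOAc, rt
Reagents that add atoms: none
Why: Hydrogenolysis of the benzylic C–O bond on palladium should free the carboxylic acid under neutral conditions that leave the depside aryl ester, the aryl methyl ether and both arenes untouched.

**Compound list**
1 | methyl (E)-3-methoxybut-2-enoate | CO/C(C)=C/C(=O)OC | starting material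
2 | (E)-3-methoxybut-2-enoic acid | CO/C(C)=C/C(=O)O | intermediate
3 | trimethylsilyl (E)-3-methoxybut-2-enoate | CO/C(C)=C/C(=O)O[Si](C)(C)C | intermediate
4 | 3-methoxy-1,1-bis(trimethylsilyloxy)buta-1,3-diene | C=C(OC)C=C(O[Si](C)(C)C)O[Si](C)(C)C | intermediate
5 | olivetolic acid (2,4-dihydroxy-6-pentylbenzoic acid) | CCCCCc1cc(O)cc(O)c1C(=O)O | starting material
6 | benzyl bromide | BrCc1ccccc1 | starting material
7 | benzyl 2,4-dihydroxy-6-pentylbenzoate | CCCCCc1cc(O)cc(O)c1C(=O)OCc1ccccc1 | intermediate
8 | but-2-ynoic acid | CC#CC(=O)O | starting material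
9 | benzyl 4-(but-2-ynoyloxy)-2-hydroxy-6-pentylbenzoate (4-(benzyloxycarbonyl)-3-hydroxy-5-pentylphenyl but-2-ynoate) | CC#CC(=O)Oc1cc(CCCCC)c(C(=O)OCc2ccccc2)c(O)c1 | intermediate
10 | benzyl 4-(but-2-ynoyloxy)-6-pentyl-2-(trimethylsilyloxy)benzoate (formed in the flask in step 6) | CC#CC(=O)Oc1cc(CCCCC)c(C(=O)OCc2ccccc2)c(O[Si](C)(C)C)c1 | intermediate
11 | benzyl 4-{[4-methoxy-2-methyl-6,6-bis(trimethylsilyloxy)cyclohexa-1,4-diene-1-carbonyl]oxy}-6-pentyl-2-(trimethylsilyloxy)benzoate (formed in the flask in step 6) | COC1=CC(O[Si](C)(C)C)(O[Si](C)(C)C)C(C(=O)Oc2cc(CCCCC)c(C(=O)OCc3ccccc3)c(O[Si](C)(C)C)c2)=C(C)C1 | intermediate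
12 | benzyl 4-{[4-methoxy-2-methyl-6-(trimethylsilyloxy)benzoyl]oxy}-6-pentyl-2-(trimethylsilyloxy)benzoate (formed in the flask in step 6) | COc1cc(C)c(C(=O)Oc2cc(CCCCC)c(C(=O)OCc3ccccc3)c(O[Si](C)(C)C)c2)c(O[Si](C)(C)C)c1 | intermediate
13 | benzyl 2-hydroxy-4-[(2-hydroxy-4-methoxy-6-methylbenzoyl)oxy]-6-pentylbenzoate | COc1cc(C)c(C(=O)Oc2cc(CCCCC)c(C(=O)OCc3ccccc3)c(O)c2)c(O)c1 | intermediate
14 | 2-hydroxy-4-[(2-hydroxy-4-methoxy-6-methylbenzoyl)oxy]-6-pentylbenzoic acid | CCCCCc1cc(OC(=O)c2c(C)cc(OC)cc2O)cc(O)c1C(=O)O | target

**Totals**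
Total step count: 7. Longest linear sequence: 5 steps (1 → 2 → 3 → 4 → 13 → 14, that is steps 1, 2, 3, 6 and 7); the ring-B branch (steps 4 and 5) joins at step 6.

**Steps most likely to fail**

Step 6. The cycloaddition to the β-methyl ynoate may be outpaced by thermal or protic decay of the diene, or the ketene acetal may add stepwise (Michael addition or acyl transfer at the aryl ester) without closing ring A. The fallback leaves the cycloaddition and forms the depside ester from a finished ring-A acid. It sets out from 7 and comes back at 13.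
- Commercial methyl 2,4-dihydroxy-6-methylbenzoate (methyl orsellinate) is methylated at its unchelated 4-hydroxyl (MeI, K2CO3, acetone) to methyl 2-hydroxy-4-methoxy-6-methylbenzoate F1.
- Saponification (KOH, aqueous DMSO, 80 °C, cold acidification) gives 2-hydroxy-4-methoxy-6-methylbenzoic acid F2.
- F2 and 7 are treated with trifluoroacetic anhydride in toluene at rt. The hindered acid is activated as 2-hydroxy-4-methoxy-6-methylbenzoic trifluoroacetic anhydride F3, which should acylate the unchelated 4-hydroxyl of 7 and give 13.
- Step 7 follows unchanged.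

Step 3. The amide base may attack silicon of the silyl ester instead of removing a γ-proton, or the ketene acetal may be lost by hydrolysis during isolation. The fallback avoids having a silyl ester present with the base. It sets out from 2 and comes back at 4.
- Acid 2 is deprotonated twice with LiN(iPr)2 (2.2 equiv, THF, −78 to 0 °C) to dilithium 3-methoxybuta-1,3-diene-1,1-diolate F4.
- F4 is silylated on both oxygens with Me3SiCl (2.5 equiv) to give 4, which is distilled and used at once in step 6.

Step 5. Site selectivity between the two phenols may be lost (acylation of both or of the chelated one), or the free phenol or DMAP may add to the activated ynoate. The fallback removes the second phenol before the acylation. It sets out from 7 and comes back at 14.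
- The 4-hydroxyl of 7 is silylated (iPr3SiCl, imidazole, DMF) to benzyl 2-hydroxy-6-pentyl-4-(triisopropylsilyloxy)benzoate F5.
- Mitsunobu etherification (BnOH, PPh3, DIAD, THF) gives benzyl 2-(benzyloxy)-6-pentyl-4-(triisopropylsilyloxy)benzoate F6.
- Bu4NF/AcOH in THF frees benzyl 2-(benzyloxy)-4-hydroxy-6-pentylbenzoate F7, which has a single hydroxyl.
- Esterification with 8 (DCC, DMAP, CH2Cl2) gives benzyl 2-(benzyloxy)-4-(but-2-ynoyloxy)-6-pentylbenzoate F8.
- F8 reacts with 4 under the thermal conditions of step 6 without prior silylation. It passes through the cyclohexa-1,4-diene cycloadduct F9 and the ring-A trimethylsilyl ether F10, and acid work-up gives benzyl 2-(benzyloxy)-4-[(2-hydroxy-4-methoxy-6-methylbenzoyl)oxy]-6-pentylbenzoate F11.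
- Hydrogenolysis of F11 under the conditions of step 7 removes the benzyl ether and the benzyl ester together and gives 14.

**Further compounds**
F1 | step 6 | methyl 2-hydroxy-4-methoxy-6-methylbenzoate | COC(=O)c1c(C)cc(OC)cc1O
F2 | step 6 | 2-hydroxy-4-methoxy-6-methylbenzoic acid | COc1cc(C)c(C(=O)O)c(O)c1
F3 | step 6 | 2-hydroxy-4-methoxy-6-methylbenzoic trifluoroacetic anhydride | COc1cc(C)c(C(=O)OC(=O)C(F)(F)F)c(O)c1
F4 | step 3 | dilithium 3-methoxybuta-1,3-diene-1,1-diolate | [Li+].[Li+].C=C(OC)C=C([O-])[O-]
F5 | step 5 | benzyl 2-hydroxy-6-pentyl-4-(triisopropylsilyloxy)benzoate | CCCCCc1cc(O[Si](C(C)C)(C(C)C)C(C)C)cc(O)c1C(=O)OCc1ccccc1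
F6 | step 5 | benzyl 2-(benzyloxy)-6-pentyl-4-(triisopropylsilyloxy)benzoate | CCCCCc1cc(O[Si](C(C)C)(C(C)C)C(C)C)cc(OCc2ccccc2)c1C(=O)OCc1ccccc1
F7 | step 5 | benzyl 2-(benzyloxy)-4-hydroxy-6-pentylbenzoate | CCCCCc1cc(O)cc(OCc2ccccc2)c1C(=O)OCc1ccccc1
F8 | step 5 | benzyl 2-(benzyloxy)-4-(but-2-ynoyloxy)-6-pentylbenzoate | CC#CC(=O)Oc1cc(CCCCC)c(C(=O)OCc2ccccc2)c(OCc2ccccc2)c1
F9 | step 5 | benzyl 2-(benzyloxy)-4-{[4-methoxy-2-methyl-6,6-bis(trimethylsilyloxy)cyclohexa-1,4-diene-1-carbonyl]oxy}-6-pentylbenzoate | COC1=CC(O[Si](C)(C)C)(O[Si](C)(C)C)C(C(=O)Oc2cc(CCCCC)c(C(=O)OCc3ccccc3)c(OCc3ccccc3)c2)=C(C)C1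
F10 | step 5 | benzyl 2-(benzyloxy)-4-{[4-methoxy-2-methyl-6-(trimethylsilyloxy)benzoyl]oxy}-6-pentylbenzoate | COc1cc(C)c(C(=O)Oc2cc(CCCCC)c(C(=O)OCc3ccccc3)c(OCc3ccccc3)c2)c(O[Si](C)(C)C)c1
F11 | step 5 | benzyl 2-(benzyloxy)-4-[(2-hydroxy-4-methoxy-6-methylbenzoyl)oxy]-6-pentylbenzoate | COc1cc(C)c(C(=O)Oc2cc(CCCCC)c(C(=O)OCc3ccccc3)c(OCc3ccccc3)c2)c(O)c1
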